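**Plan**

1. Drimane numbering is used throughout, also for acyclic intermediates: ring A = C1–C5 and C10, ring B = C5–C10, C1 carries the ester oxygen, C4 the gem-dimethyl group, C10 the angular methyl, and C11 and C12 are the formyl carbons on C9 and C8.
2. Retrosynthesis: cleave the p-coumaroyl ester and take C11/C12 back to a diester. Open ring B at C7–C8 (acetal/ketene silyl acetal aldol) and C8–C9 (enolate alkylation). Open ring A at C2–C3 and C1–C10, which leaves an acyclic neopentyl iodide bearing an (E)-enoate plus pinacol vinylboronate as the C1–C2 unit (boron as masked 1β-OH). Cut C4–C5 by an Ireland–Claisen rearrangement.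
3. Forward: acyclic chain, then ring A in one radical [4+2] annulation, then ring B, then reduction, esterification and oxidation.
4. Enabling feature: C4 is quaternary, so the C3 radical is a neopentyl radical with no β-hydrogen and no ring closure of its own. C10 is the β-carbon of an enoate that the C1 radical can reach 6-exo, so one chain event closes ring A and builds the quaternary C10.
5. Stereochemistry: C5 from an asymmetric ketone reduction relayed by 1,3-chirality transfer in the Claisen step; C10 and C1 from C5 through the chair transition state of the annulation; C9 by kinetic protonation anti to the C10 methyl.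

Key step: step 9

Remark: step 4 is written for whichever catalyst enantiomer proves to give the 2R alcohol.

**Route**

Step 1
Reactants: 1 ethyl 3-bromo-2-oxobutanoate
Product: 3 ethyl 2-oxo-3-(triphenyl-λ5-phosphanylidene)butanoate, via phosphonium bromide 2 (not isolated)
Conditions: PPh3, PhMe, 25 °C; then aq. Na2CO3, CH2Cl2, 0 °C
Reagents that add atoms: triphenylphosphine, c1ccc(cc1)P(c1ccccc1)c1ccccc1
Why: SN2 displacement of bromide by the phosphine and deprotonation of the salt should give the keto-stabilised ylide (standard Wittig reagent preparation).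

Step 2
Reactants: 4 3,3-diethoxypropan-1-ol
Product: 5 3,3-diethoxypropanal
Conditions: (COCl)2, DMSO, CH2Cl2, −78 °C; Et3N, −78 to 0 °C
Reagents that add atoms: none
Why: Swern oxidation stops at the aldehyde, and its anhydrous basic conditions leave the acetal intact.

Step 3
Reactants: 5 3,3-diethoxypropanal; 3 ethyl 2-oxo-3-(triphenyl-λ5-phosphanylidene)butanoate
Product: 6 ethyl (3E)-6,6-diethoxy-3-methyl-2-oxohex-3-enoate
Conditions: PhMe, 80 °C
Reagents that add atoms: none
Why: Wittig olefination with a stabilised α-branched acyl ylide should give the trisubstituted (E)-enone, with the aldehyde residue trans to the acyl group.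

Step 4
Reactants: 6 ethyl (3E)-6,6-diethoxy-3-methyl-2-oxohex-3-enoate
Product: 7 ethyl (2R,3E)-6,6-diethoxy-2-hydroxy-3-methylhex-3-enoate
Conditions: RuCl(p-cymene)(TsDPEN) (1 mol %, antipode giving the 2R alcohol), HCO2H/Et3N 5:2, DMF, 0 °C
Reagents that add atoms: none
Why: Noyori asymmetric transfer hydrogenation should reduce only the activated α-keto carbonyl (1,2-reduction), and the chiral catalyst differentiates its enantiotopic faces to set the carbinol centre as R.

Step 5
Reactants: 7 ethyl (2R,3E)-6,6-diethoxy-2-hydroxy-3-methylhex-3-enoate; 8 2-methylprop-2-enoyl chloride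
Product: 9 ethyl (2R,3E)-6,6-diethoxy-3-methyl-2-[(2-methylprop-2-enoyl)oxy]hex-3-enoate
Conditions: Et3N, DMAP (cat.), CH2Cl2, 0 °C
Reagents that add atoms: none
Why: DMAP-catalysed acylation of the secondary alcohol installs the methacrylate that becomes C3, C4 and the gem-dimethyl group.

Step 6
Reactants: 9 ethyl (2R,3E)-6,6-diethoxy-3-methyl-2-[(2-methylprop-2-enoyl)oxy]hex-3-enoate
Product: 12 (3R,4E)-3-(2,2-diethoxyethyl)-6-ethoxy-2,2,4-trimethyl-6-oxohex-4-enoic acid, via silyl ketene acetal 10 (not isolated), via triethylsilyl ester 11 (not isolated)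
Conditions: RhCl(PPh3)3 (2 mol %), Et3SiH, PhMe, 50 °C then 100 °C; then K2CO3 (cat.), MeOH/H2O, 0 °C
Reagents that add atoms: none
Why: Rh-catalysed 1,4-hydrosilylation of the methacrylate generates the silyl ketene acetal without base, so the acidic carbinol C–H is untouched, and the Ireland–Claisen [3,3] rearrangement through a chair transition state with CO2Et equatorial should form the C4–C5 bond and quaternary C4, transfer the carbinol configuration to C5 and give the (E)-enoate.

Step 7
Reactants: 12 (3R,4E)-3-(2,2-diethoxyethyl)-6-ethoxy-2,2,4-trimethyl-6-oxohex-4-enoic acid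
Product: 13 ethyl (2E,4R)-4-(2,2-diethoxyethyl)-6-hydroxy-3,5,5-trimethylhex-2-enoate
Conditions: BH3·SMe2, THF, 0 to 25 °C
Reagents that add atoms: none
Why: borane reduces the carboxylic acid much faster than the conjugated ester, so the neopentyl alcohol at C3 should form chemoselectively (acid reduction).

Step 8
Reactants: 13 ethyl (2E,4R)-4-(2,2-diethoxyethyl)-6-hydroxy-3,5,5-trimethylhex-2-enoate
Product: 14 ethyl (2E,4R)-4-(2,2-diethoxyethyl)-6-iodo-3,5,5-trimethylhex-2-enoate
Conditions: I2, PPh3, imidazole, PhMe, 70 °C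
Reagents that add atoms: iodine, II
Why: Appel-type iodination converts the neopentyl alcohol into the primary iodide by SN2 attack of iodide on the alkoxyphosphonium ion, without touching C5.

Step 9
Reactants: 14 ethyl (2E,4R)-4-(2,2-diethoxyethyl)-6-iodo-3,5,5-trimethylhex-2-enoate; 15 4,4,5,5-tetramethyl-2-vinyl-1,3,2-dioxaborolane
Product: 16 ethyl 2-[(1S,2S,6R)-2-(2,2-diethoxyethyl)-1,3,3-trimethyl-6-(4,4,5,5-tetramethyl-1,3,2-dioxaborolan-2-yl)cyclohexyl]acetate
Conditions: 15 (6 equiv), Bu3SnH (1.4 equiv, syringe pump, 10 h), Et3B (0.3 equiv)/air, PhH (0.03 M), 25 °C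
Reagents that add atoms: none
Why: Proposed new method: the tributylstannyl radical abstracts iodine from 14 to give the neopentyl C3 radical, which has no β-hydrogen and no feasible closure of its own (4-exo or 5-endo) and so adds to the CH2 terminus of the vinylboronate; the boron-stabilised C1 radical then attacks C10, the β-carbon of the (E)-enoate, and the α-ester radical at C9 is reduced by Bu3SnH. The closest known reaction types are Giese additions of alkyl radicals to vinylboronic esters and tin-mediated radical addition–cyclisation annulations onto enoates. Ring A closes in the 6-exo-trig mode through a chair transition state. C10 is controlled by C5: the C5 side chain sits equatorial and H5 eclipses the C9–H of the enoate (allylic 1,3-strain), which places the enoate arm equatorial and the C10 methyl axial and trans to H5; C1 is controlled by the same chair, the bulky boryl group taking the equatorial position cis to the C10 methyl. The step needs the intermolecular addition to outrun 1,5-hydrogen transfer and direct reduction of the C3 radical, and the ring closure to outrun reduction or telomerisation of the C1 radical; the excess of 15, the slow stannane addition at 25 °C and the gem-dimethyl (Thorpe–Ingold) effect at C4 should secure this. Chemoselectivity between the two alkenes follows from polarity and hindrance, since the nucleophilic C3 radical prefers the unhindered vinylboronate to the β,β-disubstituted enoate.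

Step 10
Reactants: 16 ethyl 2-[(1S,2S,6R)-2-(2,2-diethoxyethyl)-1,3,3-trimethyl-6-(4,4,5,5-tetramethyl-1,3,2-dioxaborolan-2-yl)cyclohexyl]acetate; 17 ethyl bromoacetate
Product: 18 diethyl (2RS)-2-[(1S,2S,6R)-2-(2,2-diethoxyethyl)-1,3,3-trimethyl-6-(4,4,5,5-tetramethyl-1,3,2-dioxaborolan-2-yl)cyclohexyl]butanedioate (C9 epimers)
Conditions: LiN(i-Pr)2, THF, −78 °C; 17, DMPU, −78 to −30 °C
Reagents that add atoms: none
Why: ester enolate alkylation with the reactive α-bromo ester attaches C8 and C12, and the C9 configuration may stay open because step 12 corrects it.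

Step 11
Reactants: 18 diethyl (2RS)-2-[(1S,2S,6R)-2-(2,2-diethoxyethyl)-1,3,3-trimethyl-6-(4,4,5,5-tetramethyl-1,3,2-dioxaborolan-2-yl)cyclohexyl]butanedioate
Product: 20 diethyl (4aS,8R,8aS)-3-ethoxy-5,5,8a-trimethyl-8-(4,4,5,5-tetramethyl-1,3,2-dioxaborolan-2-yl)decahydronaphthalene-1,2-dicarboxylate (mixture at C7, C8 and C9, drimane numbering), via ketene silyl acetal 19 (not isolated)
Conditions: LiN(i-Pr)2, Me3SiCl, THF, −78 °C; then Me3SiOSO2CF3 (0.2 equiv), CH2Cl2, −78 °C
Reagents that add atoms: none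
Why: kinetic deprotonation at the unhindered C8 methylene gives the ketene silyl acetal, which should close ring B by an intramolecular Mukaiyama aldol-type addition to the oxocarbenium ion released from the acetal, a six-membered closure open to both C9 epimers.

Step 12
Reactants: 20 diethyl (4aS,8R,8aS)-3-ethoxy-5,5,8a-trimethyl-8-(4,4,5,5-tetramethyl-1,3,2-dioxaborolan-2-yl)decahydronaphthalene-1,2-dicarboxylate
Product: 22 diethyl (1R,4aS,8R,8aS)-8-hydroxy-5,5,8a-trimethyl-1,4,4a,5,6,7,8,8a-octahydronaphthalene-1,2-dicarboxylate, via boronate diester 21 (not isolated)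
Conditions: KN(SiMe3)2 (3 equiv), THF, −78 to −20 °C; AcOH, −78 °C; then 30% H2O2, aq. NaHCO3, 0 to 25 °C
Reagents that add atoms: hydrogen peroxide, OO
Why: E1cB loss of ethoxide gives the C7=C8 enoate, a second deprotonation at C9 gives the cross-conjugated dienolate whose kinetic α-protonation anti to the axial C10 methyl and the C1 boryl group should set H9 α, and peroxide oxidation of the C–B bond with retention (Brown oxidation) reveals the 1β-hydroxyl.

Step 13
Reactants: 22 diethyl (1R,4aS,8R,8aS)-8-hydroxy-5,5,8a-trimethyl-1,4,4a,5,6,7,8,8a-octahydronaphthalene-1,2-dicarboxylate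
Product: 23 (1R,4aS,8S,8aS)-7,8-bis(hydroxymethyl)-4,4,8a-trimethyl-1,2,3,4,4a,5,8,8a-octahydronaphthalen-1-ol
Conditions: LiAlH4, THF, 0 °C
Reagents that add atoms: none
Why: LiAlH4 reduces both esters (the conjugated one by 1,2-addition) to the 11,12-diol at low temperature, which should leave C9 unchanged as in the classical drim-7-ene diester reduction.

Step 14
Reactants: 23 (1R,4aS,8S,8aS)-7,8-bis(hydroxymethyl)-4,4,8a-trimethyl-1,2,3,4,4a,5,8,8a-octahydronaphthalen-1-ol
Product: 24 (1R,4aS,8S,8aS)-4,4,8a-trimethyl-7,8-bis{[(triethylsilyl)oxy]methyl}-1,2,3,4,4a,5,8,8a-octahydronaphthalen-1-ol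
Conditions: Et3SiCl (2.1 equiv), imidazole, CH2Cl2, −20 °C
Reagents that add atoms: chlorotriethylsilane, CC[Si](Cl)(CC)CC
Why: the two primary hydroxyls should be silylated much faster than the hindered secondary 1β-OH next to quaternary C10 (selective silylation).

Step 15
Reactants: 25 (2E)-3-(4-hydroxyphenyl)prop-2-enoic acid
Product: 27 (2E)-3-{4-[(tert-butyldimethylsilyl)oxy]phenyl}prop-2-enoic acid, via bis-silyl derivative 26 (not isolated)
Conditions: t-BuMe2SiCl (2.2 equiv), imidazole, DMF, 25 °C; then K2CO3, MeOH/H2O, 0 °C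
Reagents that add atoms: tert-butyldimethylsilyl chloride, CC(C)(C)[Si](C)(C)Cl
Why: bis-silylation followed by selective hydrolysis of the labile silyl ester leaves the phenol protected (standard preparation of O-silyl hydroxycinnamic acids).

Step 16
Reactants: 24 (1R,4aS,8S,8aS)-4,4,8a-trimethyl-7,8-bis{[(triethylsilyl)oxy]methyl}-1,2,3,4,4a,5,8,8a-octahydronaphthalen-1-ol; 27 (2E)-3-{4-[(tert-butyldimethylsilyl)oxy]phenyl}prop-2-enoic acid
Product: 28 (1R,4aS,8S,8aS)-4,4,8a-trimethyl-7,8-bis{[(triethylsilyl)oxy]methyl}-1,2,3,4,4a,5,8,8a-octahydronaphthalen-1-yl (2E)-3-{4-[(tert-butyldimethylsilyl)oxy]phenyl}prop-2-enoate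
Conditions: 27, 2,4,6-trichlorobenzoyl chloride, Et3N, THF, 25 °C; then 24, DMAP, PhMe, 60 °C
Reagents that add atoms: none
Why: Yamaguchi esterification through the mixed anhydride should acylate the hindered equatorial 1β-OH, and C1 keeps its configuration because its C–O bond is not broken.

Step 17
Reactants: 28 (1R,4aS,8S,8aS)-4,4,8a-trimethyl-7,8-bis{[(triethylsilyl)oxy]methyl}-1,2,3,4,4a,5,8,8a-octahydronaphthalen-1-yl (2E)-3-{4-[(tert-butyldimethylsilyl)oxy]phenyl}prop-2-enoate
Product: 29 (1R,4aS,8R,8aS)-7,8-diformyl-4,4,8a-trimethyl-1,2,3,4,4a,5,8,8a-octahydronaphthalen-1-yl (2E)-3-{4-[(tert-butyldimethylsilyl)oxy]phenyl}prop-2-enoate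
Conditions: (COCl)2, DMSO, CH2Cl2, −78 to −35 °C; Et3N, −78 to −20 °C
Reagents that add atoms: none
Why: under Swern conditions primary triethylsilyl ethers are cleaved and oxidised directly to aldehydes; both alkoxysulfonium ions form before base is added, so no lactol or lactone should arise, and the cold amine treatment is the usual way to spare C9 in polygodial-type dialdehydes.

Step 18
Reactants: 29 (1R,4aS,8R,8aS)-7,8-diformyl-4,4,8a-trimethyl-1,2,3,4,4a,5,8,8a-octahydronaphthalen-1-yl (2E)-3-{4-[(tert-butyldimethylsilyl)oxy]phenyl}prop-2-enoate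
Product: 30 (1R,4aS,8R,8aS)-7,8-diformyl-4,4,8a-trimethyl-1,2,3,4,4a,5,8,8a-octahydronaphthalen-1-yl (2E)-3-(4-hydroxyphenyl)prop-2-enoate
Conditions: Bu4NF/AcOH 1:1, THF, −20 to 0 °C
Reagents that add atoms: none
Why: acetic acid-buffered fluoride cleaves the aryl silyl ether selectively (fluoride-mediated desilylation) under near-neutral conditions that should not epimerise C9 or touch the enedial and the ester.

**Compound list**

1 | ethyl 3-bromo-2-oxobutanoate | CCOC(=O)C(=O)C(C)Br | starting material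
2 | (4-ethoxy-3,4-dioxobutan-2-yl)triphenylphosphonium bromide | CCOC(=O)C(=O)C(C)[P+](c1ccccc1)(c1ccccc1)c1ccccc1.[Br-] | intermediate
3 | ethyl 2-oxo-3-(triphenyl-λ5-phosphanylidene)butanoate | CCOC(=O)C(=O)C(C)=P(c1ccccc1)(c1ccccc1)c1ccccc1 | intermediate
4 | 3,3-diethoxypropan-1-ol | CCOC(CCO)OCC | starting material
5 | 3,3-diethoxypropanal | CCOC(CC=O)OCC | intermediate
6 | ethyl (3E)-6,6-diethoxy-3-methyl-2-oxohex-3-enoate | CCOC(=O)C(=O)/C(C)=C/CC(OCC)OCC | intermediate
7 | ethyl (2R,3E)-6,6-diethoxy-2-hydroxy-3-methylhex-3-enoate | CCOC(=O)[C@H](O)/C(C)=C/CC(OCC)OCC | intermediate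
8 | 2-methylprop-2-enoyl chloride | CC(=C)C(Cl)=O | starting material
9 | ethyl (2R,3E)-6,6-diethoxy-3-methyl-2-[(2-methylprop-2-enoyl)oxy]hex-3-enoate | CCOC(=O)[C@H](OC(=O)C(C)=C)/C(C)=C/CC(OCC)OCC | intermediate
10 | ethyl (2R,3E)-6,6-diethoxy-3-methyl-2-{[2-methyl-1-(triethylsilyloxy)prop-1-en-1-yl]oxy}hex-3-enoate | CCOC(=O)[C@H](OC(O[Si](CC)(CC)CC)=C(C)C)/C(C)=C/CC(OCC)OCC | intermediate
11 | triethylsilyl (3R,4E)-3-(2,2-diethoxyethyl)-6-ethoxy-2,2,4-trimethyl-6-oxohex-4-enoate | CC[Si](CC)(CC)OC(=O)C(C)(C)[C@H](CC(OCC)OCC)/C(C)=C/C(=O)OCC | intermediate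
12 | (3R,4E)-3-(2,2-diethoxyethyl)-6-ethoxy-2,2,4-trimethyl-6-oxohex-4-enoic acid | OC(=O)C(C)(C)[C@H](CC(OCC)OCC)/C(C)=C/C(=O)OCC | intermediate
13 | ethyl (2E,4R)-4-(2,2-diethoxyethyl)-6-hydroxy-3,5,5-trimethylhex-2-enoate | OCC(C)(C)[C@H](CC(OCC)OCC)/C(C)=C/C(=O)OCC | intermediate
14 | ethyl (2E,4R)-4-(2,2-diethoxyethyl)-6-iodo-3,5,5-trimethylhex-2-enoate | ICC(C)(C)[C@H](CC(OCC)OCC)/C(C)=C/C(=O)OCC | intermediate
15 | 4,4,5,5-tetramethyl-2-vinyl-1,3,2-dioxaborolane (pinacol vinylboronate) | C=CB1OC(C)(C)C(C)(C)O1 | starting material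
16 | ethyl 2-[(1S,2S,6R)-2-(2,2-diethoxyethyl)-1,3,3-trimethyl-6-(4,4,5,5-tetramethyl-1,3,2-dioxaborolan-2-yl)cyclohexyl]acetate (1β-boryl, 5α-H, 10β-methyl) | CCOC(=O)C[C@@]1(C)[C@H](B2OC(C)(C)C(C)(C)O2)CCC(C)(C)[C@@H]1CC(OCC)OCC | intermediate
17 | ethyl bromoacetate | CCOC(=O)CBr | starting material
18 | diethyl (2RS)-2-[(1S,2S,6R)-2-(2,2-diethoxyethyl)-1,3,3-trimethyl-6-(4,4,5,5-tetramethyl-1,3,2-dioxaborolan-2-yl)cyclohexyl]butanedioate | CCOC(=O)CC(C(=O)OCC)[C@@]1(C)[C@H](B2OC(C)(C)C(C)(C)O2)CCC(C)(C)[C@@H]1CC(OCC)OCC | intermediate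
19 | ketene ethyl trimethylsilyl acetal of 18 at the C12 ester (C8=C12 enol ether) | CCOC(O[Si](C)(C)C)=CC(C(=O)OCC)[C@@]1(C)[C@H](B2OC(C)(C)C(C)(C)O2)CCC(C)(C)[C@@H]1CC(OCC)OCC | intermediate
20 | diethyl (4aS,8R,8aS)-3-ethoxy-5,5,8a-trimethyl-8-(4,4,5,5-tetramethyl-1,3,2-dioxaborolan-2-yl)decahydronaphthalene-1,2-dicarboxylate (mixture at C7, C8, C9 of the drimane skeleton) | CCOC(=O)C1C(C(=O)OCC)C(OCC)C[C@H]2C(C)(C)CC[C@@H](B3OC(C)(C)C(C)(C)O3)[C@]12C | intermediate
21 | diethyl (1R,4aS,8R,8aS)-5,5,8a-trimethyl-8-(4,4,5,5-tetramethyl-1,3,2-dioxaborolan-2-yl)-1,4,4a,5,6,7,8,8a-octahydronaphthalene-1,2-dicarboxylate | CCOC(=O)[C@H]1C(C(=O)OCC)=CC[C@H]2C(C)(C)CC[C@@H](B3OC(C)(C)C(C)(C)O3)[C@]12C | intermediate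
22 | diethyl (1R,4aS,8R,8aS)-8-hydroxy-5,5,8a-trimethyl-1,4,4a,5,6,7,8,8a-octahydronaphthalene-1,2-dicarboxylate | CCOC(=O)[C@H]1C(C(=O)OCC)=CC[C@H]2C(C)(C)CC[C@@H](O)[C@]12C | intermediate
23 | (1R,4aS,8S,8aS)-7,8-bis(hydroxymethyl)-4,4,8a-trimethyl-1,2,3,4,4a,5,8,8a-octahydronaphthalen-1-ol (drim-7-ene-1β,11,12-triol) | OC[C@H]1C(CO)=CC[C@H]2C(C)(C)CC[C@@H](O)[C@]12C | intermediate
24 | (1R,4aS,8S,8aS)-4,4,8a-trimethyl-7,8-bis{[(triethylsilyl)oxy]methyl}-1,2,3,4,4a,5,8,8a-octahydronaphthalen-1-ol | CC[Si](CC)(CC)OC[C@H]1C(CO[Si](CC)(CC)CC)=CC[C@H]2C(C)(C)CC[C@@H](O)[C@]12C | intermediate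
25 | (2E)-3-(4-hydroxyphenyl)prop-2-enoic acid (p-coumaric acid) | OC(=O)/C=C/c1ccc(O)cc1 | starting material
26 | tert-butyldimethylsilyl (2E)-3-{4-[(tert-butyldimethylsilyl)oxy]phenyl}prop-2-enoate | CC(C)(C)[Si](C)(C)OC(=O)/C=C/c1ccc(O[Si](C)(C)C(C)(C)C)cc1 | intermediate
27 | (2E)-3-{4-[(tert-butyldimethylsilyl)oxy]phenyl}prop-2-enoic acid | OC(=O)/C=C/c1ccc(O[Si](C)(C)C(C)(C)C)cc1 | intermediate
28 | (1R,4aS,8S,8aS)-4,4,8a-trimethyl-7,8-bis{[(triethylsilyl)oxy]methyl}-1,2,3,4,4a,5,8,8a-octahydronaphthalen-1-yl (2E)-3-{4-[(tert-butyldimethylsilyl)oxy]phenyl}prop-2-enoate | CC[Si](CC)(CC)OC[C@H]1C(CO[Si](CC)(CC)CC)=CC[C@H]2C(C)(C)CC[C@@H](OC(=O)/C=C/c3ccc(O[Si](C)(C)C(C)(C)C)cc3)[C@]12C | intermediate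
29 | (1R,4aS,8R,8aS)-7,8-diformyl-4,4,8a-trimethyl-1,2,3,4,4a,5,8,8a-octahydronaphthalen-1-yl (2E)-3-{4-[(tert-butyldimethylsilyl)oxy]phenyl}prop-2-enoate | O=C[C@H]1C(C=O)=CC[C@H]2C(C)(C)CC[C@@H](OC(=O)/C=C/c3ccc(O[Si](C)(C)C(C)(C)C)cc3)[C@]12C | intermediate
30 | (1R,4aS,8R,8aS)-7,8-diformyl-4,4,8a-trimethyl-1,2,3,4,4a,5,8,8a-octahydronaphthalen-1-yl (2E)-3-(4-hydroxyphenyl)prop-2-enoate | O=C[C@H]1C(C=O)=CC[C@H]2C(C)(C)CC[C@@H](OC(=O)/C=C/c3ccc(O)cc3)[C@]12C | target

**Step count**

Total step count: 18.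
Longest linear sequence: 16 steps (4 to 30 through steps 2–14 and 16–18).

**Steps most likely to fail**

Step 9 (labelled step). The bimolecular addition of the neopentyl radical to the vinylboronate may be outrun by 1,5-hydrogen transfer from the C10 methyl group or by early reduction. Closure at the fully substituted C10 may also be slower than reduction of the C1 radical or its addition to a second vinylboronate. The fallback builds the two bonds one after the other with known reactions and sets out from 13. Dess–Martin oxidation should give the neopentyl aldehyde F1. Wittig reaction with (triphenylphosphoranylidene)acetaldehyde should give the dienal ester F2. Conjugate reduction of the unhindered enal with [(Ph3P)CuH]6 should give the saturated aldehyde F3, in which the C2–C3 bond is in place. SmI2 (divalent samarium) with HMPA and t-BuOH in THF should then close ring A by a 6-exo ketyl–olefin cyclisation onto C10 to give the hydroxy ester F4. Silylation with t-BuMe2SiOSO2CF3 and 2,6-lutidine gives the silyl ether F5. Enolate alkylation with 17 as in step 10 gives the succinate F6. LiN(i-Pr)2 and Me3SiCl give the ketene silyl acetal F7, and Me3SiOSO2CF3 closes ring B to the ethoxy diester F8. KN(SiMe3)2 followed by AcOH as in step 12 gives the enoate diester F9. Bu4NF removes the silyl group and the route is rejoined at 22.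

Step 12. Deprotonation may occur at C6 in place of C9, or protonation of the dienolate may be poorly face-selective or occur at C7, which would leave C9 epimers or double-bond isomers. The fallback uses a temporary lactone for thermodynamic control and sets out from 20. KOtBu in THF at 0 °C should give the C7=C8 boronate diester as a C9 epimer mixture F10. H2O2 with aq. NaHCO3 should give the hydroxy diester mixture F11. DBU in toluene at 90 °C over 4 Å sieves equilibrates C9 through the dienolate, and only the 9β-ester can lactonise onto the 1β-hydroxyl, so the mixture should drain into the tricyclic lactone ester F12. LiAlH4 reduces lactone and ester and the route is rejoined at 23.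

Step 6. Partial 1,2-hydrosilylation, a sluggish rearrangement at the fully substituted ketene acetal terminus, or leakage through a boat transition state would lower conversion and chirality transfer. The fallback generates the enolate by metal insertion and sets out from 7. Acylation with 2-bromo-2-methylpropanoyl bromide and pyridine gives the α-bromo ester F13. Activated Zn in refluxing THF inserts into the C–Br bond, and the zinc enolate should undergo the Reformatsky–Claisen rearrangement through the same chair, which returns the route to 12.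

**Further compounds**

F1 | step 9 | ethyl (2E,4R)-4-(2,2-diethoxyethyl)-3,5,5-trimethyl-6-oxohex-2-enoate | O=CC(C)(C)[C@H](CC(OCC)OCC)/C(C)=C/C(=O)OCC
F2 | step 9 | ethyl (2E,4R,6E)-4-(2,2-diethoxyethyl)-3,5,5-trimethyl-8-oxoocta-2,6-dienoate | O=C/C=C/C(C)(C)[C@H](CC(OCC)OCC)/C(C)=C/C(=O)OCC
F3 | step 9 | ethyl (2E,4S)-4-(2,2-diethoxyethyl)-3,5,5-trimethyl-8-oxooct-2-enoate | O=CCCC(C)(C)[C@H](CC(OCC)OCC)/C(C)=C/C(=O)OCC
F4 | step 9 | ethyl 2-[2-(2,2-diethoxyethyl)-6-hydroxy-1,3,3-trimethylcyclohexyl]acetate, configured as 16 (hydroxyl in place of the boryl group) | CCOC(=O)C[C@@]1(C)[C@H](O)CCC(C)(C)[C@@H]1CC(OCC)OCC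
F5 | step 9 | tert-butyldimethylsilyl ether of F4 | CCOC(=O)C[C@@]1(C)[C@H](O[Si](C)(C)C(C)(C)C)CCC(C)(C)[C@@H]1CC(OCC)OCC
F6 | step 9 | diethyl 2-[6-(tert-butyldimethylsilyloxy)-2-(2,2-diethoxyethyl)-1,3,3-trimethylcyclohexyl]butanedioate, ring configured as 18 (C9 epimers) | CCOC(=O)CC(C(=O)OCC)[C@@]1(C)[C@H](O[Si](C)(C)C(C)(C)C)CCC(C)(C)[C@@H]1CC(OCC)OCC
F7 | step 9 | ketene ethyl trimethylsilyl acetal of F6 at the C12 ester | CCOC(O[Si](C)(C)C)=CC(C(=O)OCC)[C@@]1(C)[C@H](O[Si](C)(C)C(C)(C)C)CCC(C)(C)[C@@H]1CC(OCC)OCC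
F8 | step 9 | diethyl 8-(tert-butyldimethylsilyloxy)-3-ethoxy-5,5,8a-trimethyldecahydronaphthalene-1,2-dicarboxylate, configured as 20 | CCOC(=O)C1C(C(=O)OCC)C(OCC)C[C@H]2C(C)(C)CC[C@@H](O[Si](C)(C)C(C)(C)C)[C@]12C
F9 | step 9 | tert-butyldimethylsilyl ether of 22 | CCOC(=O)[C@H]1C(C(=O)OCC)=CC[C@H]2C(C)(C)CC[C@@H](O[Si](C)(C)C(C)(C)C)[C@]12C
F10 | step 12 | C9 epimer mixture of 21 | CCOC(=O)C1C(C(=O)OCC)=CC[C@H]2C(C)(C)CC[C@@H](B3OC(C)(C)C(C)(C)O3)[C@]12C
F11 | step 12 | C9 epimer mixture of 22 | CCOC(=O)C1C(C(=O)OCC)=CC[C@H]2C(C)(C)CC[C@@H](O)[C@]12C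
F12 | step 12 | ethyl 1β-hydroxydrim-7-en-12-oate 11-carboxylic acid 11,1-lactone (γ-lactone from C11 to the 1β-oxygen, 9α-H, C7=C8, ethyl ester at C12) | CCOC(=O)C1=CC[C@H]2C(C)(C)CC[C@H]3OC(=O)[C@@H]1[C@]23C
F13 | step 6 | ethyl (2R,3E)-2-[(2-bromo-2-methylpropanoyl)oxy]-6,6-diethoxy-3-methylhex-3-enoate | CCOC(=O)[C@H](OC(=O)C(C)(C)Br)/C(C)=C/CC(OCC)OCC
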